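The route rests on making the C3–C4 bond of the (2E,4E)-4-methylocta-2,4-dienoate last. The C4(Me)=C5(H) alkene is read as a 2-alkyne: in one pot, syn hydrozirconation of methyl alkyne 34 (zirconium steered to C4 by the branched C6 stereocentre), zinc transmetalation and Negishi coupling with the (E)-3-iodoacrylate 23 of the C5 hydroxyl of the dihydropyranone ring join both halves and fix both diene geometries. The alkyne comes from a Johnson–Claisen chirality transfer; the lactone half from a desymmetrised meso-2,4-dimethylpentanediol, (S)-but-3-yn-2-ol, alkoxyallylboration and ring-closing metathesis.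

Key step: step 19

Assumption: compounds 1, 5, 13, 22, 24, 25 and (−)-Ipc2BOMe are taken as purchasable; locants C1–C8 refer to the dienoate chain, ring locants to the 2H-pyran-2-one.

**Lactone half (steps 1–13)**

Step 1
Reactants: 1 meso-2,4-dimethylglutaric anhydride
Product: 2 meso-(2R,4S)-2,4-dimethylpentane-1,5-diol
Conditions: LiAlH4, THF, 0 °C → reflux; aqueous work-up
Reagents that add atoms: none
Why: Hydride reduction of the cyclic anhydride converts both acyl carbons to CH2OH without touching the α-carbons, so the cis (meso) relationship of the two methyl groups is carried into the diol.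

Step 2
Reactants: 2 meso-(2R,4S)-2,4-dimethylpentane-1,5-diol
Product: 3 (2R,4S)-5-acetoxy-2,4-dimethylpentan-1-ol
Conditions: lipase AK (Pseudomonas fluorescens), vinyl acetate, THF, rt
Reagents that add atoms: vinyl acetate, C=COC(C)=O
Why: Lipase-catalysed desymmetrisation of a meso diol by irreversible transesterification should acetylate the hydroxymethyl arm on the (S)-configured carbon, which fixes the absolute configuration of both methyl-bearing centres of the side chain at once.

Step 3
Reactants: 3 (2R,4S)-5-acetoxy-2,4-dimethylpentan-1-ol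
Product: 4 (2S,4R)-5-iodo-2,4-dimethylpentyl acetate
Conditions: I2, PPh3, imidazole, CH2Cl2, 0 °C → rt
Reagents that add atoms: iodine, [I][I]
Why: Appel-type iodination acts only at the primary CH2OH and leaves the acetate and both stereocentres untouched.

Step 4
Reactants: 5 (S)-but-3-yn-2-ol
Product: 6 (S)-tert-butyl(but-3-yn-2-yloxy)dimethylsilane
Conditions: TBSCl, imidazole, CH2Cl2, 0 °C → rt
Reagents that add atoms: tert-butyldimethylsilyl chloride, CC(C)(C)[Si](C)(C)Cl
Why: Standard silylation of a secondary alcohol; the carbinol stereocentre of the side chain is taken from the chiral pool and no bond to it is broken.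

Step 5
Reactants: 6 (S)-tert-butyl(but-3-yn-2-yloxy)dimethylsilane
Product: 8 (S)-[(3-bromobut-3-en-2-yl)oxy](tert-butyl)dimethylsilane, via bromoboration adduct 7 (not isolated)
Conditions: B-bromo-9-BBN, CH2Cl2, 0 °C; then AcOH, 0 °C → rt
Reagents that add atoms: B-bromo-9-borabicyclo[3.3.1]nonane, BrB1C2CCCC1CCC2
Why: Syn bromoboration of a terminal alkyne places bromine on the internal carbon and boron on the terminus, and protonolysis of the alkenyl C–B bond by acetic acid should leave the 2-bromo-1-alkene (Markovnikov hydrobromination by haloboration/protodeboronation).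

Step 6
Reactants: 4 (2S,4R)-5-iodo-2,4-dimethylpentyl acetate; 8 (S)-[(3-bromobut-3-en-2-yl)oxy](tert-butyl)dimethylsilane
Product: 10 (2S,4R,7S)-7-[(tert-butyldimethylsilyl)oxy]-2,4-dimethyl-6-methylideneoctyl acetate, via alkylzinc iodide 9 (not isolated)
Conditions: Zn (activated with BrCH2CH2Br and TMSCl), DMA, 40 °C; then 8, PdCl2(dppf) (5 mol %), THF, 50 °C
Reagents that add atoms: none
Why: Zinc inserts into the primary C–I bond in the presence of the acetate, and an sp3–sp2 Negishi coupling with the 2-bromoalkene builds the 1,1-disubstituted alkene of the side chain without touching any stereocentre.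

Step 7
Reactants: 10 (2S,4R,7S)-7-[(tert-butyldimethylsilyl)oxy]-2,4-dimethyl-6-methylideneoctyl acetate
Product: 11 (2S,4R,7S)-7-[(tert-butyldimethylsilyl)oxy]-2,4-dimethyl-6-methylideneoctan-1-ol
Conditions: K2CO3 (0.2 equiv), MeOH, rt
Reagents that add atoms: none
Why: Base-catalysed transesterification removes the primary acetate while the secondary silyl ether is stable to carbonate in methanol.

Step 8
Reactants: 11 (2S,4R,7S)-7-[(tert-butyldimethylsilyl)oxy]-2,4-dimethyl-6-methylideneoctan-1-ol
Product: 12 (2S,4R,7S)-7-[(tert-butyldimethylsilyl)oxy]-2,4-dimethyl-6-methylideneoctanal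
Conditions: Dess–Martin periodinane, NaHCO3, CH2Cl2, 0 °C → rt; used at once
Reagents that add atoms: none
Why: Buffered Dess–Martin oxidation gives the α-methyl aldehyde under non-enolising conditions, so the adjacent stereocentre should not epimerise.

Step 9
Reactants: 12 (2S,4R,7S)-7-[(tert-butyldimethylsilyl)oxy]-2,4-dimethyl-6-methylideneoctanal; 13 allyl 4-methoxyphenyl ether
Product: 18 (3R,4R,5S,7R,10S)-10-[(tert-butyldimethylsilyl)oxy]-3-(4-methoxyphenoxy)-5,7-dimethyl-9-methylideneundec-1-en-4-ol, via allyllithium 14 (not isolated), via methoxyborate complex 15 (not isolated), via allylborane 16 (not isolated), via borinate ester 17 (not isolated)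
Conditions: 13, sec-BuLi, THF, −78 °C; (−)-Ipc2BOMe, −78 °C; BF3·OEt2, −78 °C; then 12, −78 °C; then NaOH aq, H2O2, 0 °C → rt
Reagents that add atoms: none
Why: Brown (Z)-γ-alkoxyallylboration through a chair Zimmerman–Traxler transition state: the Z geometry of the allylborane sets the syn relationship of the two oxygens (ring C5 and C6), and the isopinocampheyl groups derived from (+)-α-pinene direct attack to the Si face of the aldehyde to give the (R)-carbinol, overriding the aldehyde's own anti-Felkin preference (reagent control in a mismatched pair).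

Step 10
Reactants: 18 (3R,4R,5S,7R,10S)-10-[(tert-butyldimethylsilyl)oxy]-3-(4-methoxyphenoxy)-5,7-dimethyl-9-methylideneundec-1-en-4-ol
Product: 19 (3R,4R,5S,7R,10S)-10-[(tert-butyldimethylsilyl)oxy]-3-(4-methoxyphenoxy)-5,7-dimethyl-9-methylideneundec-1-en-4-yl acrylate
Conditions: acryloyl chloride, iPr2NEt, DMAP (cat.), CH2Cl2, −20 → 0 °C
Reagents that add atoms: acryloyl chloride, C=CC(Cl)=O
Why: O-Acylation of the only free hydroxyl installs the acrylate needed for ring closure, with no change at any stereocentre.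

Step 11
Reactants: 19 (3R,4R,5S,7R,10S)-10-[(tert-butyldimethylsilyl)oxy]-3-(4-methoxyphenoxy)-5,7-dimethyl-9-methylideneundec-1-en-4-yl acrylate
Product: 20 (5R,6R)-6-[(2S,4R,7S)-7-[(tert-butyldimethylsilyl)oxy]-4-methyl-6-methylideneoctan-2-yl]-5-(4-methoxyphenoxy)-5,6-dihydro-2H-pyran-2-one
Conditions: second-generation Grubbs catalyst RuCl2(=CHPh)(PCy3)(H2IMes) (5 mol %), CH2Cl2 (dilute), 40 °C
Reagents that add atoms: none
Why: Ring-closing metathesis between the acrylate and the monosubstituted vinyl group closes the six-membered unsaturated lactone, while the hindered 1,1-disubstituted alkene of the side chain should not compete.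

Step 12
Reactants: 20 (5R,6R)-6-[(2S,4R,7S)-7-[(tert-butyldimethylsilyl)oxy]-4-methyl-6-methylideneoctan-2-yl]-5-(4-methoxyphenoxy)-5,6-dihydro-2H-pyran-2-one
Product: 21 (5R,6R)-6-[(2S,4R,7S)-7-[(tert-butyldimethylsilyl)oxy]-4-methyl-6-methylideneoctan-2-yl]-5-hydroxy-5,6-dihydro-2H-pyran-2-one
Conditions: (NH4)2Ce(NO3)6, MeCN/H2O (4:1), 0 °C
Reagents that add atoms: none
Why: Oxidative dearylation of the 4-methoxyphenyl ether by tetravalent cerium releases the C5 hydroxyl with its C–O bond intact (retention), under conditions that a secondary TBS ether and the alkenes should survive.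

Step 13
Reactants: 21 (5R,6R)-6-[(2S,4R,7S)-7-[(tert-butyldimethylsilyl)oxy]-4-methyl-6-methylideneoctan-2-yl]-5-hydroxy-5,6-dihydro-2H-pyran-2-one; 22 (E)-3-iodoacrylic acid
Product: 23 (5R,6R)-6-[(2S,4R,7S)-7-[(tert-butyldimethylsilyl)oxy]-4-methyl-6-methylideneoctan-2-yl]-2-oxo-5,6-dihydro-2H-pyran-5-yl (E)-3-iodoacrylate
Conditions: N,N'-diisopropylcarbodiimide, DMAP (0.1 equiv), CH2Cl2, 0 °C
Reagents that add atoms: none
Why: Steglich esterification at low temperature with little nucleophilic catalyst acylates the C5 hydroxyl with retention and should keep the E geometry of the β-iodoacrylate.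

**Alkyne half (steps 14–18)**

Step 14
Reactants: 24 but-2-yn-1-ol; 25 1-(triphenylphosphoranylidene)propan-2-one
Product: 27 (E)-hept-3-en-5-yn-2-one, via but-2-ynal 26 (not isolated)
Conditions: activated MnO2, 25, CH2Cl2, rt
Reagents that add atoms: none
Why: Tandem oxidation/Wittig olefination: MnO2 oxidises the propargylic alcohol to the volatile ynal, which the stabilised ylide traps in situ to give the E-enone.

Step 15
Reactants: 27 (E)-hept-3-en-5-yn-2-one
Product: 28 (R,E)-hept-3-en-5-yn-2-ol
Conditions: (S)-2-methyl-CBS-oxazaborolidine (0.2 equiv), catecholborane, toluene, −78 °C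
Reagents that add atoms: none
Why: Corey–Bakshi–Shibata reduction: the (S)-oxazaborolidine differentiates the alkenyl (large) and methyl (small) groups and should deliver hydride to give the (R)-allylic alcohol by 1,2-reduction.

Step 16
Reactants: 28 (R,E)-hept-3-en-5-yn-2-ol
Product: 31 ethyl (3R,4E)-3-(prop-1-yn-1-yl)hex-4-enoate, via mixed orthoester 29 (not isolated), via ketene acetal 30 (not isolated)
Conditions: MeC(OEt)3, propionic acid (cat.), 135 °C, EtOH distilled off
Reagents that add atoms: triethyl orthoacetate, CCOC(C)(OCC)OCC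
Why: Johnson–Claisen [3,3]-sigmatropic rearrangement through a chair transition state with the carbinol methyl equatorial transfers the C–O chirality suprafacially to the new C–C bond, setting the propargylic stereocentre (future C6 of the dienoate) as R and the new alkene as E.

Step 17
Reactants: 31 ethyl (3R,4E)-3-(prop-1-yn-1-yl)hex-4-enoate
Product: 33 (S)-2-(prop-1-yn-1-yl)butane-1,4-diol, via ozonide 32 (not isolated)
Conditions: O3, CH2Cl2, −78 °C (Sudan Red 7B end point), N2 purge; then LiBH4, THF, −78 °C → rt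
Reagents that add atoms: ozone, [O-][O+]=O
Why: Ozonolysis cleaves the 1,2-disubstituted alkene far faster than the internal alkyne, and borohydride reduces the ozonide directly to the primary alcohol and the ethyl ester to the second one, so the propargylic centre should never rest next to a free aldehyde.

Step 18
Reactants: 33 (S)-2-(prop-1-yn-1-yl)butane-1,4-diol
Product: 34 (S)-1,4-bis[(tert-butyldimethylsilyl)oxy]-2-(prop-1-yn-1-yl)butane
Conditions: TBSCl, imidazole, DMF, rt
Reagents that add atoms: tert-butyldimethylsilyl chloride, CC(C)(C)[Si](C)(C)Cl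
Why: Silylation of both primary hydroxyls removes all acidic protons before hydrozirconation and leaves the stereocentre untouched.

**Fragment union and deprotection (steps 19–20)**

Step 19
Reactants: 34 (S)-1,4-bis[(tert-butyldimethylsilyl)oxy]-2-(prop-1-yn-1-yl)butane; 23 (5R,6R)-6-[(2S,4R,7S)-7-[(tert-butyldimethylsilyl)oxy]-4-methyl-6-methylideneoctan-2-yl]-2-oxo-5,6-dihydro-2H-pyran-5-yl (E)-3-iodoacrylate
Product: 37 (5R,6R)-6-[(2S,4R,7S)-7-[(tert-butyldimethylsilyl)oxy]-4-methyl-6-methylideneoctan-2-yl]-2-oxo-5,6-dihydro-2H-pyran-5-yl (2E,4E,6S)-8-[(tert-butyldimethylsilyl)oxy]-6-{[(tert-butyldimethylsilyl)oxy]methyl}-4-methylocta-2,4-dienoate, via alkenylzirconocene 35 (not isolated), via alkenylzinc chloride 36 (not isolated)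
Conditions: 34 (1.6 equiv), Cp2Zr(H)Cl, THF, 50 °C; then ZnCl2 (THF), 0 °C; then 23 (1.0 equiv), Pd(PPh3)4 (5 mol %), THF, 0 °C → rt
Reagents that add atoms: none
Why: Cp2Zr(H)Cl adds syn across the C4≡C5 triple bond of 34 and, under equilibrating conditions, zirconium should settle on C4 next to the small methyl group, not on C5 next to the branched C6 stereocentre, giving the (E)-alkenylzirconocene 35. Transmetalation to zinc (36) and a Negishi cross-coupling (oxidative addition of zerovalent palladium into the C–I bond of 23, transmetalation, reductive elimination) then forge the C3–C4 bond with retention at both alkene carbons. The closest known reaction type is the one-pot hydrozirconation/zirconium-to-zinc transmetalation/palladium-catalysed coupling of 2-alkynes with (E)-β-iodoacrylates that is used to make trisubstituted (E,E)-dienoates. No ring is closed and no stereocentre is created; the C4=C5 E geometry is controlled by the syn H–Zr addition and the C2=C3 E geometry by stereoretentive coupling of the (E)-iodide. The step needs regioselectivity (C4 against C5 metalation), secured by the steric contrast between methyl and the CH(CH2OTBS)CH2CH2OTBS group, and chemoselectivity, secured because the alkenylzinc is too soft to attack the lactone or esters and the C(sp2)–I bond is the only site that adds to palladium. The alkyne is used in excess so that the iodide is the limiting partner.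

Step 20
Reactants: 37 tris-TBS ether of the target
Product: 38 CNP0219019.1: (5R,6R)-6-[(2S,4R,7S)-7-hydroxy-4-methyl-6-methylideneoctan-2-yl]-2-oxo-5,6-dihydro-2H-pyran-5-yl (2E,4E,6S)-8-hydroxy-6-(hydroxymethyl)-4-methylocta-2,4-dienoate
Conditions: HF·pyridine, pyridine, THF, 0 °C → rt
Reagents that add atoms: none
Why: Buffered fluoride-mediated desilylation removes the two primary and the one secondary allylic TBS ether under mildly acidic conditions that should not open the lactone, migrate the dienoate ester or isomerise the diene.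

**Compound list**

1 | meso-2,4-dimethylglutaric anhydride, (3R,5S)-3,5-dimethyloxane-2,6-dione | C[C@H]1C[C@@H](C)C(=O)OC1=O | starting material
2 | meso-(2R,4S)-2,4-dimethylpentane-1,5-diol | OC[C@H](C)C[C@H](C)CO | intermediate
3 | (2R,4S)-5-acetoxy-2,4-dimethylpentan-1-ol | OC[C@H](C)C[C@H](C)COC(C)=O | intermediate
4 | (2S,4R)-5-iodo-2,4-dimethylpentyl acetate | IC[C@H](C)C[C@H](C)COC(C)=O | intermediate
5 | (S)-but-3-yn-2-ol | C#C[C@H](C)O | starting material
6 | (S)-tert-butyl(but-3-yn-2-yloxy)dimethylsilane | C#C[C@H](C)O[Si](C)(C)C(C)(C)C | intermediate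
7 | (S,Z)-9-{2-bromo-3-[(tert-butyldimethylsilyl)oxy]but-1-en-1-yl}-9-borabicyclo[3.3.1]nonane (formed in the flask) | Br/C(=C\B1C2CCCC1CCC2)[C@H](C)O[Si](C)(C)C(C)(C)C | intermediate
8 | (S)-[(3-bromobut-3-en-2-yl)oxy](tert-butyl)dimethylsilane | C=C(Br)[C@H](C)O[Si](C)(C)C(C)(C)C | intermediate
9 | [(2R,4S)-5-acetoxy-2,4-dimethylpentyl]zinc iodide (formed in the flask) | I[Zn]C[C@H](C)C[C@H](C)COC(C)=O | intermediate
10 | (2S,4R,7S)-7-[(tert-butyldimethylsilyl)oxy]-2,4-dimethyl-6-methylideneoctyl acetate | C=C(C[C@H](C)C[C@H](C)COC(C)=O)[C@H](C)O[Si](C)(C)C(C)(C)C | intermediate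
11 | (2S,4R,7S)-7-[(tert-butyldimethylsilyl)oxy]-2,4-dimethyl-6-methylideneoctan-1-ol | C=C(C[C@H](C)C[C@H](C)CO)[C@H](C)O[Si](C)(C)C(C)(C)C | intermediate
12 | (2S,4R,7S)-7-[(tert-butyldimethylsilyl)oxy]-2,4-dimethyl-6-methylideneoctanal | C=C(C[C@H](C)C[C@H](C)C=O)[C@H](C)O[Si](C)(C)C(C)(C)C | intermediate
13 | allyl 4-methoxyphenyl ether | C=CCOc1ccc(OC)cc1 | starting material
14 | [(Z)-3-(4-methoxyphenoxy)allyl]lithium (formed in the flask) | [Li]C/C=C\Oc1ccc(OC)cc1 | intermediate
15 | lithium [(Z)-3-(4-methoxyphenoxy)allyl]bis(isopinocampheyl)(methoxy)borate (formed in the flask) | [Li+].CO[B-](C/C=C\Oc1ccc(OC)cc1)([C@@H]1C[C@@H]2C[C@H]([C@H]1C)C2(C)C)[C@@H]1C[C@@H]2C[C@H]([C@H]1C)C2(C)C | intermediate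
16 | [(Z)-3-(4-methoxyphenoxy)allyl]bis(isopinocampheyl)borane (formed in the flask) | COc1ccc(O/C=C\CB([C@@H]2C[C@@H]3C[C@H]([C@H]2C)C3(C)C)[C@@H]2C[C@@H]3C[C@H]([C@H]2C)C3(C)C)cc1 | intermediate
17 | bis(isopinocampheyl)borinate ester of 18 (formed in the flask) | C=C(C[C@H](C)C[C@H](C)[C@@H](OB([C@@H]1C[C@@H]2C[C@H]([C@H]1C)C2(C)C)[C@@H]1C[C@@H]2C[C@H]([C@H]1C)C2(C)C)[C@H](Oc1ccc(OC)cc1)C=C)[C@H](C)O[Si](C)(C)C(C)(C)C | intermediate
18 | (3R,4R,5S,7R,10S)-10-[(tert-butyldimethylsilyl)oxy]-3-(4-methoxyphenoxy)-5,7-dimethyl-9-methylideneundec-1-en-4-ol | C=C(C[C@H](C)C[C@H](C)[C@@H](O)[C@H](Oc1ccc(OC)cc1)C=C)[C@H](C)O[Si](C)(C)C(C)(C)C | intermediate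
19 | (3R,4R,5S,7R,10S)-10-[(tert-butyldimethylsilyl)oxy]-3-(4-methoxyphenoxy)-5,7-dimethyl-9-methylideneundec-1-en-4-yl acrylate | C=C(C[C@H](C)C[C@H](C)[C@@H](OC(=O)C=C)[C@H](Oc1ccc(OC)cc1)C=C)[C@H](C)O[Si](C)(C)C(C)(C)C | intermediate
20 | (5R,6R)-6-[(2S,4R,7S)-7-[(tert-butyldimethylsilyl)oxy]-4-methyl-6-methylideneoctan-2-yl]-5-(4-methoxyphenoxy)-5,6-dihydro-2H-pyran-2-one | C=C(C[C@H](C)C[C@H](C)[C@H]1OC(=O)C=C[C@H]1Oc2ccc(OC)cc2)[C@H](C)O[Si](C)(C)C(C)(C)C | intermediate
21 | (5R,6R)-6-[(2S,4R,7S)-7-[(tert-butyldimethylsilyl)oxy]-4-methyl-6-methylideneoctan-2-yl]-5-hydroxy-5,6-dihydro-2H-pyran-2-one | C=C(C[C@H](C)C[C@H](C)[C@H]1OC(=O)C=C[C@H]1O)[C@H](C)O[Si](C)(C)C(C)(C)C | intermediate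
22 | (E)-3-iodoacrylic acid | OC(=O)/C=C/I | starting material
23 | (5R,6R)-6-[(2S,4R,7S)-7-[(tert-butyldimethylsilyl)oxy]-4-methyl-6-methylideneoctan-2-yl]-2-oxo-5,6-dihydro-2H-pyran-5-yl (E)-3-iodoacrylate | C=C(C[C@H](C)C[C@H](C)[C@H]1OC(=O)C=C[C@H]1OC(=O)/C=C/I)[C@H](C)O[Si](C)(C)C(C)(C)C | intermediate
24 | but-2-yn-1-ol | CC#CCO | starting material
25 | 1-(triphenylphosphoranylidene)propan-2-one | CC(=O)C=P(c1ccccc1)(c1ccccc1)c1ccccc1 | starting material
26 | but-2-ynal (formed in the flask) | CC#CC=O | intermediate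
27 | (E)-hept-3-en-5-yn-2-one | CC#C/C=C/C(C)=O | intermediate
28 | (R,E)-hept-3-en-5-yn-2-ol | C[C@@H](O)/C=C/C#CC | intermediate
29 | (R,E)-2-(1,1-diethoxyethoxy)hept-3-en-5-yne, mixed orthoester (formed in the flask) | C[C@@H](OC(C)(OCC)OCC)/C=C/C#CC | intermediate
30 | (R,E)-2-[(1-ethoxyvinyl)oxy]hept-3-en-5-yne, ketene acetal (formed in the flask) | C[C@@H](OC(=C)OCC)/C=C/C#CC | intermediate
31 | ethyl (3R,4E)-3-(prop-1-yn-1-yl)hex-4-enoate | CCOC(=O)C[C@@H](C#CC)/C=C/C | intermediate
32 | ethyl (3S)-3-(5-methyl-1,2,4-trioxolan-3-yl)hex-4-ynoate, ozonide as a mixture at the trioxolane carbons (formed in the flask) | CCOC(=O)C[C@@H](C#CC)C1OOC(C)O1 | intermediate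
33 | (S)-2-(prop-1-yn-1-yl)butane-1,4-diol | CC#C[C@@H](CO)CCO | intermediate
34 | (S)-1,4-bis[(tert-butyldimethylsilyl)oxy]-2-(prop-1-yn-1-yl)butane | CC#C[C@@H](CO[Si](C)(C)C(C)(C)C)CCO[Si](C)(C)C(C)(C)C | intermediate
35 | chloro{(S,E)-5-[(tert-butyldimethylsilyl)oxy]-3-{[(tert-butyldimethylsilyl)oxy]methyl}pent-1-en-1-yl-1-methyl}zirconocene, zirconium on C4 (formed in the flask) | Cl[Zr](C1C=CC=C1)(C1C=CC=C1)/C(C)=C/[C@@H](CO[Si](C)(C)C(C)(C)C)CCO[Si](C)(C)C(C)(C)C | intermediate
36 | corresponding (E)-alkenylzinc chloride, zinc on C4 (formed in the flask) | Cl[Zn]/C(C)=C/[C@@H](CO[Si](C)(C)C(C)(C)C)CCO[Si](C)(C)C(C)(C)C | intermediate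
37 | tris-TBS ether of the target (name as in step 19) | C=C(C[C@H](C)C[C@H](C)[C@H]1OC(=O)C=C[C@H]1OC(=O)/C=C/C(C)=C/[C@@H](CO[Si](C)(C)C(C)(C)C)CCO[Si](C)(C)C(C)(C)C)[C@H](C)O[Si](C)(C)C(C)(C)C | intermediate
38 | CNP0219019.1 (name as in step 20) | C=C(C[C@H](C)C[C@H](C)[C@H]1OC(=O)C=C[C@H]1OC(=O)/C=C/C(C)=C/[C@@H](CO)CCO)[C@H](C)O | target

**Step count**

Total: 20 steps. Longest linear sequence: 13 steps (1, 2, 3, 6, 7, 8, 9, 10, 11, 12, 13, 19, 20).

**Steps most likely to fail**

1. Step 19 (key step). The alkenylzirconium regioisomers may not equilibrate fully. Hydride left over from the hydrozirconation may also be passed on to zinc and palladium, so that the iodoacrylate is hydrodehalogenated or the enoate lactone is reduced. The fallback sets out from 34 and 21 and returns at 37. Alkyne 34 is hydrozirconated alone (Cp2Zr(H)Cl, THF, 50 °C) and quenched with iodine to give (S,E)-1,4-bis[(tert-butyldimethylsilyl)oxy]-2-(2-iodoprop-1-en-1-yl)butane F1, which is purified free of any regioisomer and of all hydride. Alcohol 21 is acylated with acryloyl chloride and iPr2NEt to the C5 acrylate F2. A Mizoroki–Heck reaction of F1 with F2 (Pd(OAc)2, Bu4NCl, K2CO3, DMF, rt → 40 °C) then makes the same C3–C4 bond with the polarity of the partners reversed and should give 37.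

2. Step 9. The pairing of the chiral borane with the α-methyl aldehyde is mismatched, so facial selectivity at the aldehyde may erode and the C5/C6 diastereomers may be hard to separate. The fallback sets out from 13 and 12 and returns at 18. Ether 13 is lithiated (sec-BuLi, THF, −78 °C) and trapped with Bu3SnCl to give tributyl[(Z)-3-(4-methoxyphenoxy)allyl]stannane F3. Addition of F3 to 12 promoted by BF3·OEt2 (CH2Cl2, −78 °C) runs through an open transition state in which substrate (Felkin) control and the syn preference of γ-alkoxyallylstannanes both favour the all-syn triad of 18, so no chiral reagent has to override the aldehyde.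

3. Step 17. The propargylic centre may enolise while it sits next to an aldehyde-level carbon, and ozone may attack the alkyne. The fallback sets out from 31 and returns at 33. Ester 31 is first reduced (LiAlH4, Et2O, 0 °C) to (3R,4E)-3-(prop-1-yn-1-yl)hex-4-en-1-ol F4. The alkene alone is then dihydroxylated (OsO4 cat., N-methylmorpholine N-oxide, acetone/H2O), which leaves the alkyne untouched, to give (3S)-3-(prop-1-yn-1-yl)hexane-1,4,5-triol F5. Glycol cleavage with NaIO4 releases the aldehyde only as its five-membered lactol with the C1 hydroxyl, and NaBH4 added to the same flask reduces it to 33.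

Further compounds
F1 | step 19 | (S,E)-1,4-bis[(tert-butyldimethylsilyl)oxy]-2-(2-iodoprop-1-en-1-yl)butane | I/C(C)=C/[C@@H](CO[Si](C)(C)C(C)(C)C)CCO[Si](C)(C)C(C)(C)C
F2 | step 19 | (5R,6R)-6-[(2S,4R,7S)-7-[(tert-butyldimethylsilyl)oxy]-4-methyl-6-methylideneoctan-2-yl]-2-oxo-5,6-dihydro-2H-pyran-5-yl acrylate | C=C(C[C@H](C)C[C@H](C)[C@H]1OC(=O)C=C[C@H]1OC(=O)C=C)[C@H](C)O[Si](C)(C)C(C)(C)C
F3 | step 9 | tributyl[(Z)-3-(4-methoxyphenoxy)allyl]stannane | CCCC[Sn](CCCC)(CCCC)C/C=C\Oc1ccc(OC)cc1
F4 | step 17 | (3R,4E)-3-(prop-1-yn-1-yl)hex-4-en-1-ol | OCC[C@@H](C#CC)/C=C/C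
F5 | step 17 | (3S)-3-(prop-1-yn-1-yl)hexane-1,4,5-triol (mixture at C4 and C5) | OCC[C@@H](C#CC)C(O)C(C)O
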